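(The numbers in the tables were computed for an exercise; scatter was added.)

1. 1000 turnovers is what each second catalyst owes in this flask, if each capture agent takes one substrate, at [capture agent] 6.00 mM against [substrate] 20 mM, and the rest becomes target. I read that one-to-one count from late readings of trapped intermediate, 5.60 mM in epsilon and 5.20 mM in eta, both near that charge.

| flask | substrate | reagent | capture agent | free catalyst | second catalyst | remark | time |
|---|---|---|---|---|---|---|---|
| epsilon | 20 mM | 2 equiv | 6 mM | 2.5 mol% | 0.07 mol% | the very flask that is asked about, followed so far |  |
| eta | 10 mM | 2 equiv | 6 mM | 2.5 mol% | 0.07 mol% | run made earlier |  |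
| flask | 20 mM | 2.00 equiv | 6.00 mM | 2.5 mol% | 0.07 mol% |  | 8.0 d |

| run | time / d | trapped intermediate / % | target / % |
|---|---|---|---|
| epsilon | 0.167 | 21 | 28 |
| epsilon | 0.500 | 28 | 64 |
| epsilon | 0.833 | 26 | 71 |
| epsilon | 1.25 | 29 | 72 |
| epsilon | 2.08 | 27 | 74 |
| epsilon | 2.50 | 28 | 74 |
| epsilon | 3.00 | 29 | 71 |
| eta | 1.25 | 52 | 48 |
| eta | 2.50 | 50 | 47 |
| eta | 3.00 | 52 | 48 |
| eta | 5.00 | 50 | 49 |
| eta | 6.00 | 53 | 48 |
| eta | 8.00 | 52 | 49 |

(readings scatter by 1.5 percentage points)

- share of trapped intermediate in trapped intermediate plus target at 12 min
- share of trapped intermediate in trapped intermediate plus target at 6.0 h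
- share of trapped intermediate in trapped intermediate plus target at 8.0 d
- which of trapped intermediate and target there is more of at 8.0 d

- the earlier runs were read with a standard deviation of 1.5 percentage points
- a reading or a percentage of target counts all its forms, free or not

2. You get the pace from the first epsilon reading: 2400 d⁻¹, the turnover frequency. But that is one window. From 0.167 d to 0.500 d the epsilon readings give 1540 d⁻¹, which is slower, so I take the slower pace.

3. That gives 0.647 d as the clearing time, the turnovers owed divided by the turnover rate. Could anything move after it? In the eta run trapped intermediate reads 52% at 1.25 d and 52% at 8.00 d, so I expect no drift. Since 8.0 d is far longer than the clearing time, I carry the epsilon share read at 2.50 d, 27.5%, to the end.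

4. At the first pace, I estimate target at 12 min near 1.40%. The share in the first epsilon reading is 42.9%, but it need not hold that early. If capture waits on something that must build up while turnover runs from the start, the share at 12 min lies below it. So that is my call: below 42.9%, without a firmer number.

5. The forecast gives 56% at 12 min, 37% at 6.0 h and 28% at 8.0 d, with target ahead. It holds that “the initial share is about 58%”. My reckoning differs at 12 min, where the forecast stands above 42.9%.

6. The flask gives shares of 30.3% at 12 min, 38.2% at 6.0 h and 27.6% at 8.0 d, with target ahead.

    substrate + free catalyst → free catalyst + open intermediate (k = 21.9 M⁻¹ min⁻¹)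
    second catalyst + open intermediate ⇌ catalyst intermediate (K = 710 M⁻¹, k = 9800 M⁻¹ min⁻¹)
    reagent + catalyst intermediate → second catalyst + target (k = 56.6 M⁻¹ min⁻¹)
    open intermediate + capture agent → trapped intermediate (k = 0.745 M⁻¹ min⁻¹)
    substrate + target ⇌ idle adduct, settled at all times (K = 480 M⁻¹)

At 0.800 d, past the clearing time of 0.647 d, this flask holds target at 69.4% and trapped intermediate at 27.5%. Take the neighbouring flask with 0.042 mol% of second catalyst. At the same turnover frequency its clearing time becomes 1.08 d, longer than in this flask but shorter than the run. Its share at 6.0 h is 50.6%, against 38.2% here. At 8.0 d that neighbouring flask has 0% of its substrate left and trapped intermediate at 29.7%, with 0.96% of its capture agent remaining.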